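**Strategy.** Everything rests on the C2–C1′ bond between the pyridone ring and the side chain. That chain, eleven CH2 groups ending in C12′(=O)CH3, contains exactly the thirteen carbons of 1-methylcyclododecanol cut at its ring C1–C2 bond. In the key step the alkoxyl radical from 1-methylcyclododecyl hydroperoxide undergoes β-scission. This unmasks the remote methyl ketone and releases the primary 12-oxotridecyl radical, which adds to the free C2–H of protonated 4-chloro-3-methoxyquinoline (Minisci substitution). One operation thus attaches the complete, unprotected keto chain to a preformed core. The precursors are a C12 carbocycle and a 2-unsubstituted quinoline whose chlorine blocks C4 and later becomes the quinolone carbonyl.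

Key step: step 5

Assumption: the target has no stereocentre and no stereogenic double bond, so no stereocontrol is needed. It is drawn and delivered as the 4(1H)-quinolone tautomer.

Step 1
Reactants: 1 cyclododecanone
Product: 2 1-methylcyclododecan-1-ol
Conditions: MeMgBr (1.3 equiv), THF, 0 °C to rt; aq. NH4Cl
Reagents that add atoms: methylmagnesium bromide, C[Mg]Br
Why: Grignard 1,2-addition to a ketone; the carbinol carbon carries two identical ring arms, so no stereocentre arises.

Step 2
Reactants: 2 1-methylcyclododecan-1-ol
Product: 3 1-hydroperoxy-1-methylcyclododecane (1-methylcyclododecyl hydroperoxide)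
Conditions: 50% aq. H2O2 (excess), conc. H2SO4 (cat.), CH2Cl2, 0 °C to rt, vigorous stirring; used as a solution, not distilled
Reagents that add atoms: hydrogen peroxide, OO
Why: Acid-catalysed perhydrolysis (SN1) of a tertiary alcohol, in which excess H2O2 traps the tertiary cation and any alkene from E1 loss is re-protonated to the same cation.

Step 3
Reactants: 4 quinolin-3-ol
Product: 5 4-chloroquinolin-3-ol
Conditions: NCS (1.0 equiv), MeCN, rt to 50 °C
Reagents that add atoms: N-chlorosuccinimide, O=C1CCC(=O)N1Cl
Why: Electrophilic aromatic chlorination of a phenol; C4 corresponds to C1 of 2-naphthol, so attack there gives an O-stabilised arenium ion with the benzo ring still aromatic, which attack at C2 cannot.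

Step 4
Reactants: 5 4-chloroquinolin-3-ol
Product: 6 4-chloro-3-methoxyquinoline
Conditions: MeI (1.1 equiv), K2CO3, DMF, rt
Reagents that add atoms: iodomethane, CI
Why: Williamson ether synthesis; the phenoxide is the strongest nucleophile present and the 4-chlorine lowers the nucleophilicity of the ring nitrogen, which should favour O- over N-methylation.

Step 5
Reactants: 3 1-hydroperoxy-1-methylcyclododecane; 6 4-chloro-3-methoxyquinoline
Product: 9 13-(4-chloro-3-methoxyquinolin-2-yl)tridecan-2-one, via 1-methylcyclododecyloxyl radical 7 (not isolated), via 12-oxotridecyl radical 8 (not isolated)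
Conditions: 6 (1 equiv, ca. 0.3 M), TFA (2 equiv), FeSO4·7H2O (0.3 equiv), degassed MeCN–H2O 4:1, 40 °C; slow addition of 3 (2.5 equiv) in MeCN
Reagents that add atoms: none
Why: Fe(II) cleaves the O–O bond of 3 by single-electron reduction to the tertiary alkoxyl radical 7, whose β-scission breaks a ring C1–C2 bond, turns C1 into the methyl ketone and leaves the primary, nucleophilic radical 8; 8 adds to C2 of protonated 6, and Fe(III) oxidises the adduct, which loses H+ and re-aromatises, so that iron turns over and the O–O bond is the only oxidant. The closest known reaction type is the Minisci reaction with ω-oxoalkyl radicals made from 1-methylcycloalkyl hydroperoxides and Fe(II) salts, here applied to a twelve-membered ring. No ring is closed (one carbocycle is opened) and no stereocentre is formed. Ring opening has to beat loss of a methyl radical and transannular hydrogen abstraction: a primary alkyl radical is a better leaving fragment than methyl, two equivalent ring bonds are available, the transannular strain of the C12 ring is released, and the aqueous acidic medium, by hydrogen bonding to the oxyl oxygen and the developing carbonyl, speeds β-scission and slows hydrogen abstraction. Site selectivity needs attack at C2 only: protonation puts the largest LUMO coefficients on C2 and C4, C4 is blocked by chlorine, the 3-methoxy group favours its ortho position, and after reaction no activated C–H remains, so over-alkylation is excluded. A high concentration of 6 and slow addition of 3 should let bimolecular capture outrun 1,5-hydrogen shift and dimerisation of 8.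

Step 6
Reactants: 9 13-(4-chloro-3-methoxyquinolin-2-yl)tridecan-2-one
Product: 10 3-methoxy-2-(12-oxotridecyl)quinolin-4(1H)-one (target)
Conditions: 4 M aq. HCl–1,4-dioxane 1:1, 100 °C
Reagents that add atoms: water, O
Why: Acid-promoted SNAr hydrolysis (addition–elimination of water on the 4-chloroquinolinium ion) followed by tautomerisation to the 4(1H)-quinolone; the aryl methyl ether and the ketone should be inert to hot dilute aqueous HCl.

**Compound list**
1 | cyclododecanone | O=C1CCCCCCCCCCC1 | starting material
2 | 1-methylcyclododecan-1-ol | CC1(O)CCCCCCCCCCC1 | intermediate
3 | 1-hydroperoxy-1-methylcyclododecane | CC1(OO)CCCCCCCCCCC1 | intermediate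
4 | quinolin-3-ol | Oc1cnc2ccccc2c1 | starting material
5 | 4-chloroquinolin-3-ol | Oc1cnc2ccccc2c1Cl | intermediate
6 | 4-chloro-3-methoxyquinoline | COc1cnc2ccccc2c1Cl | intermediate
7 | 1-methylcyclododecyloxyl radical | CC1([O])CCCCCCCCCCC1 | intermediate
8 | 12-oxotridecyl radical | [CH2]CCCCCCCCCCC(C)=O | intermediate
9 | 13-(4-chloro-3-methoxyquinolin-2-yl)tridecan-2-one | COc1c(CCCCCCCCCCCC(C)=O)nc2ccccc2c1Cl | intermediate
10 | 3-methoxy-2-(12-oxotridecyl)quinolin-4(1H)-one | COc1c(CCCCCCCCCCCC(C)=O)[nH]c2ccccc2c1=O | target

Total step count: 6. Longest linear sequence: 4 steps (steps 1, 2, 5, 6 or steps 3, 4, 5, 6).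

**Steps most likely to fail**

Step 5. Transannular hydrogen abstraction or loss of a methyl radical in the alkoxyl radical may compete with ring opening, so that too little primary radical reaches the heteroarene.
- The fallback makes the same radical without any ring opening. It sets out from 6 and comes back at 9.
- Commercial 11-bromoundecanoic acid is used to alkylate the sodium enolate of ethyl acetoacetate (NaOEt, EtOH, reflux). This gives racemic 12-(ethoxycarbonyl)-13-oxotetradecanoic acid F1.
- Saponification and acidic decarboxylation give 13-oxotetradecanoic acid F2.
- A classical decarboxylative Minisci reaction of F2 with 6 (AgNO3 cat., (NH4)2S2O8, TFA, MeCN–H2O, 70 °C) should give 9.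

Step 2. Elimination to alkenes, acid-induced rearrangement of the peroxide, or poor phase contact of the waxy alcohol may prevent clean perhydrolysis.
- The fallback installs the peroxide by a radical route instead of an ionic one. It sets out from 1 and comes back at 3.
- Wittig methylenation of 1 (Ph3P=CH2, THF) gives methylidenecyclododecane F3.
- Cobalt-catalysed Markovnikov hydrosilylperoxidation of Mukaiyama–Isayama type (Co(acac)2 cat., O2, Et3SiH) gives triethyl[(1-methylcyclododecyl)peroxy]silane F4.
- Mild desilylation (cat. HCl, MeOH) releases 3.

Step 6. Displacement of a chloride flanked by the 3-methoxy group and the peri C5–H may be sluggish. Forcing conditions may cause cleavage of the methyl ether or acid-catalysed self-condensation at the ketone.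
- The fallback replaces hydrolysis by displacement followed by hydrogenolysis. It sets out from 9 and comes back at 10.
- SNAr with sodium benzyloxide (NaH, BnOH, 80 °C) gives 13-[4-(benzyloxy)-3-methoxyquinolin-2-yl]tridecan-2-one F5.
- Neutral hydrogenolysis (H2, Pd/C, EtOH, rt) should give 10.

**Further compounds**
F1 | step 5 | 12-(ethoxycarbonyl)-13-oxotetradecanoic acid (racemic) | CCOC(=O)C(CCCCCCCCCCC(=O)O)C(C)=O
F2 | step 5 | 13-oxotetradecanoic acid | CC(=O)CCCCCCCCCCCC(=O)O
F3 | step 2 | methylidenecyclododecane | C=C1CCCCCCCCCCC1
F4 | step 2 | triethyl[(1-methylcyclododecyl)peroxy]silane | CC[Si](CC)(CC)OOC1(C)CCCCCCCCCCC1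
F5 | step 6 | 13-[4-(benzyloxy)-3-methoxyquinolin-2-yl]tridecan-2-one | COc1c(CCCCCCCCCCCC(C)=O)nc2ccccc2c1OCc1ccccc1
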